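**Retrosynthetic overview**
- Last bond: C3'–C4' of the side-chain diene, by Suzuki–Miyaura coupling of an alkenyl bromide already on the finished ring with a benzyl-substituted alkenylboronate; C1 is carried as an aldehyde and oxidised to the methyl ester just before.
- Key disconnection, C4–C5 and O2–C3 in one pot: a formal (4+2) union of the four-atom unit C5–C6–O1–O2 (a β-iodo tertiary peroxide, masked as a perketal) with the C3=C4 edge of pent-2-enal, used as its silyl dienol ether.
- Enabling feature: in the 1,2-dioxane ring (O1–O2–C3–C4–C5–C6), C3 carries O2 and lies β to the C1 carbonyl, and the methyl-bearing C4 is γ to it. C3=C4 is therefore the distal double bond of a dienol of pent-2-enal: a C5 radical attacks C4, and the enal so formed takes up O2 at C3 by 6-exo oxa-Michael addition.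
- The quaternary peroxide carbon C6 comes from (S)-2-methylglycidol by alkynylation, Negishi carboalumination, epoxide re-formation and acid-catalysed perhydrolysis with inversion.
- Ring order: the 1,2-dioxane is the only ring and is closed in the key step; C6 is set before it, C3 by the amine catalyst, C4 by dynamic kinetic resolution.

Key step: step 9

Assumption: the sense of induction of the prolinol catalyst follows the usual shielding model of its E-iminium ion, and the perhydrolysis in step 5 runs with inversion; if either sense proved opposite, the enantiomeric catalyst or (R)-2-methylglycidol would be used.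

**Step 1**
Reactants: 1 (S)-2-methylglycidol
Product: 2 (R)-(2-methyloxiran-2-yl)methyl 4-methylbenzenesulfonate
Conditions: TsCl, Et3N, DMAP (cat.), CH2Cl2, 0 °C
Reagents that add atoms: 4-methylbenzenesulfonyl chloride, Cc1ccc(cc1)S(Cl)(=O)=O
Why: Sulfonylation of the primary alcohol leaves the epoxide and the quaternary stereocentre untouched and turns the hydroxymethyl arm into the latent terminus of a later epoxide.

**Step 2**
Reactants: 2 (R)-(2-methyloxiran-2-yl)methyl 4-methylbenzenesulfonate
Product: 4 (R)-2-hydroxy-2-methylpent-4-yn-1-yl 4-methylbenzenesulfonate, via silylalkyne 3 (not isolated)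
Conditions: LiC≡CSiMe3, BF3·OEt2, THF, −78 °C; crude product: Bu4NF, AcOH, THF, 0 °C
Reagents that add atoms: lithium (trimethylsilyl)acetylide, [Li]C#C[Si](C)(C)C
Why: BF3-promoted alkynylation should open the epoxide at its CH2 carbon (the tosyloxymethyl group disfavours ionisation at the tertiary carbon) without breaking the C–O bond of the stereocentre, and buffered fluoride should remove the alkynyl silyl group without closing the tosylate to an epoxide.

**Step 3**
Reactants: 4 (R)-2-hydroxy-2-methylpent-4-yn-1-yl 4-methylbenzenesulfonate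
Product: 6 (2R,4E)-5-bromo-2-hydroxy-2,4-dimethylpent-4-en-1-yl 4-methylbenzenesulfonate, via alkenylalane 5 (not isolated)
Conditions: Me3Al (3 equiv), Cp2ZrCl2 (0.25 equiv), CH2Cl2, 0 °C to 23 °C; then NBS, THF, −30 °C to 0 °C
Reagents that add atoms: trimethylaluminium, C[Al](C)C; N-bromosuccinimide, BrN1C(=O)CCC1=O
Why: Negishi carboalumination adds methyl and aluminium syn across the terminal alkyne with aluminium at the terminus, and bromodealumination with retention should give the E-alkenyl bromide.

**Step 4**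
Reactants: 6 (2R,4E)-5-bromo-2-hydroxy-2,4-dimethylpent-4-en-1-yl 4-methylbenzenesulfonate
Product: 7 (R)-2-[(E)-3-bromo-2-methylprop-2-en-1-yl]-2-methyloxirane
Conditions: K2CO3, MeOH, 0 °C to 23 °C
Reagents that add atoms: none
Why: Intramolecular Williamson displacement of the primary tosylate by the tertiary alkoxide (3-exo-tet) forms the epoxide without touching the C–O bond of the stereocentre.

**Step 5**
Reactants: 7 (R)-2-[(E)-3-bromo-2-methylprop-2-en-1-yl]-2-methyloxirane
Product: 8 (2S,4E)-5-bromo-2-hydroperoxy-2,4-dimethylpent-4-en-1-ol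
Conditions: anhydrous H2O2 (ca. 2 M in Et2O, 8 equiv), H3PMo12O40 (3 mol %), Et2O, 0 °C to 23 °C
Reagents that add atoms: hydrogen peroxide, OO
Why: Heteropolyacid-catalysed perhydrolysis of a 2,2-disubstituted epoxide should occur at the tertiary carbon in a borderline SN2 opening with inversion, which sets the peroxide-bearing stereocentre C6, while the electron-poor bromoalkene should not be epoxidised.

**Step 6**
Reactants: 8 (2S,4E)-5-bromo-2-hydroperoxy-2,4-dimethylpent-4-en-1-ol
Product: 9 (2S,4E)-5-bromo-2-[(2-methoxypropan-2-yl)peroxy]-2,4-dimethylpent-4-en-1-ol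
Conditions: 2-methoxypropene (1.1 equiv), PPTS (5 mol %), CH2Cl2, −20 °C
Reagents that add atoms: 2-methoxypropene, COC(C)=C
Why: In this acid-catalysed perketalisation the more acidic, α-effect-nucleophilic hydroperoxide should add to the enol ether faster than the primary alcohol.

**Step 7**
Reactants: 9 (2S,4E)-5-bromo-2-[(2-methoxypropan-2-yl)peroxy]-2,4-dimethylpent-4-en-1-ol
Product: 11 (1E,4S)-1-bromo-5-iodo-4-[(2-methoxypropan-2-yl)peroxy]-2,4-dimethylpent-1-ene, via triflate 10 (not isolated)
Conditions: Tf2O, 2,6-lutidine, CH2Cl2, −78 °C; then NaI, acetone, −78 °C to 0 °C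
Reagents that add atoms: trifluoromethanesulfonic anhydride (its atoms stay only in intermediate 10), FC(F)(F)S(=O)(=O)OS(=O)(=O)C(F)(F)F; sodium iodide, [Na+].[I-]
Why: SN2 displacement at this neopentyl-type carbon needs the best leaving group (triflate) and a small soft nucleophile (iodide), and no stereocentre is involved.

**Step 8**
Reactants: 12 (E)-pent-2-enal
Product: 13 tert-butyldimethyl[(1E,3E)-penta-1,3-dien-1-yloxy]silane
Conditions: TBSOTf, Et3N, Et2O, 0 °C
Reagents that add atoms: tert-butyldimethylsilyl trifluoromethanesulfonate, CC(C)(C)[Si](C)(C)OS(=O)(=O)C(F)(F)F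
Why: O-Silylation of the enal followed by γ-deprotonation is the standard silyl dienol ether formation; the geometry of the enol double bond does not matter for the next step.

**Step 9**
Reactants: 11 (1E,4S)-1-bromo-5-iodo-4-[(2-methoxypropan-2-yl)peroxy]-2,4-dimethylpent-1-ene; 13 tert-butyldimethyl[(1E,3E)-penta-1,3-dien-1-yloxy]silane
Product: 16 2-[(3S,4R,6R)-6-[(E)-3-bromo-2-methylprop-2-en-1-yl]-4,6-dimethyl-1,2-dioxan-3-yl]acetaldehyde, via perketal enal 14 (not isolated), via hydroperoxy enal 15 (not isolated)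
Conditions: 13 (2 equiv), fac-Ir(ppy)3 (1 mol %), 1,2-epoxybutane (3 equiv), MeCN (0.5 M), 450 nm LEDs, 20 °C; then MeOH, PPTS (10 mol %), 0 °C; then CHCl3 (0.05 M), (S)-2-{bis[3,5-bis(trifluoromethyl)phenyl][(trimethylsilyl)oxy]methyl}pyrrolidine (20 mol %), 4-nitrobenzoic acid (20 mol %), −10 °C
Reagents that add atoms: none
Why: Proposed new method: the excited trivalent iridium complex should transfer an electron to the primary C–I bond of 11 (the alkenyl bromide and the dialkyl-type perketal are much harder to reduce), the β-peroxyalkyl radical should add to the methyl-bearing terminus C4 of 13 because only there an oxygen-stabilised allyl radical results, and the tetravalent iridium should oxidise that radical to a silyloxocarbenium ion that hands its silyl group to iodide (trapped by the epoxide) and leaves E-enal 14; the closest known reaction type is the photoredox radical–polar crossover alkylation of silyl enol ethers. Acidic methanol then frees the hydroperoxide and the secondary amine turns 15 into its iminium ion, whose β-carbon C3 takes up the hydroperoxide oxygen in a 6-exo-trig oxa-Michael closure of the 1,2-dioxane, the closest known type being the amine-catalysed enantioselective β-peroxidation of enals. C3 is set by the catalyst, whose bulky diarylsilyloxymethyl group shields one face of the E-iminium ion so that oxygen adds to the face that gives 3S. C4, formed without control in the radical step, is set by dynamic kinetic resolution: iminium ion and dienamine interconvert the two C4 epimers, and only the 4R epimer reaches a chair transition state with the C4 methyl and the C3 side chain both equatorial, which gives the 3,4-trans ring, while C6 is not touched. The step needs radical capture to outrun collapse of the radical onto its own O–O bond (secured by 13 at high concentration), chemoselective activation of the sp3 C–I bond, and kinetic control of the ring closure, so the last stage is run cold and stopped before retro-oxa-Michael equilibration.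

**Step 10**
Reactants: 16 2-[(3S,4R,6R)-6-[(E)-3-bromo-2-methylprop-2-en-1-yl]-4,6-dimethyl-1,2-dioxan-3-yl]acetaldehyde
Product: 18 methyl 2-[(3S,4R,6R)-6-[(E)-3-bromo-2-methylprop-2-en-1-yl]-4,6-dimethyl-1,2-dioxan-3-yl]acetate, via carboxylic acid 17 (not isolated)
Conditions: NaClO2, NaH2PO4, 2-methyl-2-butene, t-BuOH/H2O, 0 °C; then Me3SiCHN2, MeOH/PhMe, 0 °C
Reagents that add atoms: sodium chlorite, [Na+].[O-]Cl=O; trimethylsilyldiazomethane, C[Si](C)(C)C=[N+]=[N-]
Why: Pinnick oxidation is weakly acidic and should leave the dialkyl peroxide and the alkenyl bromide alone, and the acid is methylated by diazomethane released from the silyl reagent and methanol.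

**Step 11**
Reactants: 19 (but-2-yn-1-yl)benzene
Product: 21 [(2E)-3-iodobut-2-en-1-yl]benzene, via alkenylzirconocene 20 (not isolated)
Conditions: Cp2Zr(H)Cl (1.3 equiv), THF, 23 °C to 40 °C; then I2, 0 °C
Reagents that add atoms: chloridobis(cyclopentadienyl)hydridozirconium (atoms other than hydrogen stay only in intermediate 20), [H][Zr](Cl)(C1C=CC=C1)C1C=CC=C1; iodine, II
Why: Hydrozirconation adds H and Zr syn and, after equilibration with a slight excess of reagent, should place zirconium on the less hindered methyl-bearing carbon, and iodinolysis proceeds with retention.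

**Step 12**
Reactants: 21 [(2E)-3-iodobut-2-en-1-yl]benzene
Product: 22 4,4,5,5-tetramethyl-2-[(2Z)-4-phenylbut-2-en-2-yl]-1,3,2-dioxaborolane (boron trans to the benzyl group)
Conditions: B2pin2, PdCl2(PPh3)2 (3 mol %), PPh3 (6 mol %), KOPh, PhMe, 50 °C
Reagents that add atoms: bis(pinacolato)diboron, CC1(C)OB(OC1(C)C)B1OC(C)(C)C(C)(C)O1
Why: Miyaura borylation of an alkenyl iodide keeps the alkene geometry (the descriptor changes only because boron ranks below carbon).

**Step 13**
Reactants: 18 methyl 2-[(3S,4R,6R)-6-[(E)-3-bromo-2-methylprop-2-en-1-yl]-4,6-dimethyl-1,2-dioxan-3-yl]acetate; 22 4,4,5,5-tetramethyl-2-[(2Z)-4-phenylbut-2-en-2-yl]-1,3,2-dioxaborolane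
Product: 23 methyl 2-[(3S,4R,6R)-6-[(2E,4E)-2,4-dimethyl-6-phenylhexa-2,4-dien-1-yl]-4,6-dimethyl-1,2-dioxan-3-yl]acetate
Conditions: PdCl2(dppf) (5 mol %), K3PO4, THF/H2O 10:1, 40 °C
Reagents that add atoms: none
Why: Suzuki–Miyaura coupling is stereoretentive at both alkenyl partners, hindered dialkyl peroxides are known to tolerate palladium-catalysed cross-coupling, and any retro-oxa-Michael opening under the mild base should re-close to the same, more stable 3,4-trans isomer.

**Compound list**
1 | (S)-2-methylglycidol | C[C@]1(CO)CO1 | starting material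
2 | (R)-(2-methyloxiran-2-yl)methyl 4-methylbenzenesulfonate | C[C@]1(COS(=O)(=O)c2ccc(C)cc2)CO1 | intermediate
3 | (R)-2-hydroxy-2-methyl-5-(trimethylsilyl)pent-4-yn-1-yl 4-methylbenzenesulfonate | O[C@](C)(CC#C[Si](C)(C)C)COS(=O)(=O)c1ccc(C)cc1 | intermediate
4 | (R)-2-hydroxy-2-methylpent-4-yn-1-yl 4-methylbenzenesulfonate | O[C@](C)(CC#C)COS(=O)(=O)c1ccc(C)cc1 | intermediate
5 | [(1E,4R)-4-[(dimethylalumanyl)oxy]-2,4-dimethyl-5-(tosyloxy)pent-1-en-1-yl]dimethylalumane | C[Al](C)O[C@](C)(C/C(C)=C/[Al](C)C)COS(=O)(=O)c1ccc(C)cc1 | intermediate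
6 | (2R,4E)-5-bromo-2-hydroxy-2,4-dimethylpent-4-en-1-yl 4-methylbenzenesulfonate | O[C@](C)(C/C(C)=C/Br)COS(=O)(=O)c1ccc(C)cc1 | intermediate
7 | (R)-2-[(E)-3-bromo-2-methylprop-2-en-1-yl]-2-methyloxirane | C[C@@]1(C/C(C)=C/Br)CO1 | intermediate
8 | (2S,4E)-5-bromo-2-hydroperoxy-2,4-dimethylpent-4-en-1-ol | OO[C@@](C)(C/C(C)=C/Br)CO | intermediate
9 | (2S,4E)-5-bromo-2-[(2-methoxypropan-2-yl)peroxy]-2,4-dimethylpent-4-en-1-ol | COC(C)(C)OO[C@@](C)(C/C(C)=C/Br)CO | intermediate
10 | (2S,4E)-5-bromo-2-[(2-methoxypropan-2-yl)peroxy]-2,4-dimethylpent-4-en-1-yl trifluoromethanesulfonate | COC(C)(C)OO[C@@](C)(C/C(C)=C/Br)COS(=O)(=O)C(F)(F)F | intermediate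
11 | (1E,4S)-1-bromo-5-iodo-4-[(2-methoxypropan-2-yl)peroxy]-2,4-dimethylpent-1-ene | COC(C)(C)OO[C@@](C)(C/C(C)=C/Br)CI | intermediate
12 | (E)-pent-2-enal | CC/C=C/C=O | starting material
13 | tert-butyldimethyl[(1E,3E)-penta-1,3-dien-1-yloxy]silane | C/C=C/C=C/O[Si](C)(C)C(C)(C)C | intermediate
14 | (2E,4RS,6R,8E)-9-bromo-6-[(2-methoxypropan-2-yl)peroxy]-4,6,8-trimethylnona-2,8-dienal | O=C/C=C/C(C)C[C@@](C)(OOC(C)(C)OC)C/C(C)=C/Br | intermediate
15 | (2E,4RS,6R,8E)-9-bromo-6-hydroperoxy-4,6,8-trimethylnona-2,8-dienal | O=C/C=C/C(C)C[C@@](C)(OO)C/C(C)=C/Br | intermediate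
16 | 2-[(3S,4R,6R)-6-[(E)-3-bromo-2-methylprop-2-en-1-yl]-4,6-dimethyl-1,2-dioxan-3-yl]acetaldehyde | O=CC[C@@H]1OO[C@@](C)(C/C(C)=C/Br)C[C@H]1C | intermediate
17 | 2-[(3S,4R,6R)-6-[(E)-3-bromo-2-methylprop-2-en-1-yl]-4,6-dimethyl-1,2-dioxan-3-yl]acetic acid | OC(=O)C[C@@H]1OO[C@@](C)(C/C(C)=C/Br)C[C@H]1C | intermediate
18 | methyl 2-[(3S,4R,6R)-6-[(E)-3-bromo-2-methylprop-2-en-1-yl]-4,6-dimethyl-1,2-dioxan-3-yl]acetate | COC(=O)C[C@@H]1OO[C@@](C)(C/C(C)=C/Br)C[C@H]1C | intermediate
19 | (but-2-yn-1-yl)benzene | CC#CCc1ccccc1 | starting material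
20 | chloridobis(cyclopentadienyl)[(2E)-4-phenylbut-2-en-2-yl]zirconium | Cl[Zr](/C(C)=C/Cc1ccccc1)(C1C=CC=C1)C1C=CC=C1 | intermediate
21 | [(2E)-3-iodobut-2-en-1-yl]benzene | I/C(C)=C/Cc1ccccc1 | intermediate
22 | 4,4,5,5-tetramethyl-2-[(2Z)-4-phenylbut-2-en-2-yl]-1,3,2-dioxaborolane | CC1(C)OB(/C(C)=C/Cc2ccccc2)OC1(C)C | intermediate
23 | methyl 2-[(3S,4R,6R)-6-[(2E,4E)-2,4-dimethyl-6-phenylhexa-2,4-dien-1-yl]-4,6-dimethyl-1,2-dioxan-3-yl]acetate | COC(=O)C[C@@H]1OO[C@@](C)(C/C(C)=C/C(C)=C/Cc2ccccc2)C[C@H]1C | target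

**Step count**
Total: 13 steps. Longest linear sequence: 10 steps (steps 1 to 7, 9, 10 and 13).

**Steps most likely to fail**

Step 9 (Proposed new method). What may go wrong:
- The β-peroxyalkyl radical may collapse onto its own O–O bond (epoxide formation) before it is captured.
- The excited photocatalyst may reduce the perketal.
- Epimerisation at C4 may be too slow, so that the ring closure ends as a simple kinetic resolution.
- The enamine formed after ring closure may attack the O–O bond.

Fallback by known chemistry, setting out from epoxide 7 and coming back at ester 18: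
- Isomerisation of 7 with diethylaluminium 2,2,6,6-tetramethylpiperidide (PhMe, 0 °C; proton abstraction from the methyl group) should give the allylic alcohol (4E)-5-bromo-4-methyl-2-methylidenepent-4-en-1-ol F1.
- Appel bromination (CBr4, PPh3) gives the allylic bromide (1E)-1-bromo-4-(bromomethyl)-2-methylpenta-1,4-diene F2.
- Evans alkylation of the sodium enolate of (S)-4-benzyl-3-propanoyl-1,3-oxazolidin-2-one with F2 (NaHMDS, THF, −78 °C) sets C4 in the imide (4S)-4-benzyl-3-[(2R,6E)-7-bromo-2,6-dimethyl-4-methylidenehept-6-enoyl]-1,3-oxazolidin-2-one F3.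
- LiBH4 releases the auxiliary and gives the alcohol (2R,6E)-7-bromo-2,6-dimethyl-4-methylidenehept-6-en-1-ol F4.
- Dess–Martin oxidation gives the aldehyde (2R,6E)-7-bromo-2,6-dimethyl-4-methylidenehept-6-enal F5.
- Wittig reaction with methyl (triphenylphosphoranylidene)acetate gives the enoate methyl (2E,4R,8E)-9-bromo-4,8-dimethyl-6-methylidenenona-2,8-dienoate F6.
- Mukaiyama–Isayama peroxidation of the 1,1-disubstituted alkene (Co(acac)2, O2, Et3SiH) gives the silyl peroxide methyl (2E,4R,8E)-9-bromo-4,6,8-trimethyl-6-[(triethylsilyl)peroxy]nona-2,8-dienoate F7 as both C6 epimers.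
- Desilylation (HF·pyridine) and Et3N in CF3CH2OH then close the ring by oxa-Michael addition trans to the C4 methyl group.

This fallback gives no control at C6, so 18 would have to be separated from its C6 epimer.

Step 5. What may go wrong: an SN1-like opening that leaks configuration at C6, or attack of H2O2 at the primary carbon.

Fallback, setting out from 7 and coming back at 11:
- Ring expansion of 7 with dimethylsulfoxonium methylide (Me3S(O)I, KOt-Bu, t-BuOH, 50 °C) leaves the C–O bond of the stereocentre intact and gives the oxetane (R)-2-[(E)-3-bromo-2-methylprop-2-en-1-yl]-2-methyloxetane F8.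
- Lewis-acid-promoted opening by H2O2 (Me3SiOTf, Et2O, −78 °C), a reaction type known to run with predominant inversion at tertiary oxetane carbons, gives the hydroperoxy alcohol (3S,5E)-6-bromo-3-hydroperoxy-3,5-dimethylhex-5-en-1-ol F9.
- Perketal formation as in step 6 gives the alcohol (3S,5E)-6-bromo-3-[(2-methoxypropan-2-yl)peroxy]-3,5-dimethylhex-5-en-1-ol F10.
- Oxidation (TEMPO, PhI(OAc)2, MeCN/H2O) gives the acid (3S,5E)-6-bromo-3-[(2-methoxypropan-2-yl)peroxy]-3,5-dimethylhex-5-enoic acid F11.
- Iododecarboxylation (PhI(OAc)2, I2, visible light) removes the extra carbon and gives 11; the primary radical should be caught by iodine far faster than it can attack the O–O bond.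

Step 7. What may go wrong: slow SN2 at the neopentyl-type carbon, and participation of the peroxide oxygen leading to a dioxetane or a rearrangement.

Fallback, setting out from 7 and coming back at perketal enal 14: the radical precursor is changed from a halide to a redox-active ester. Acid F11, made from 7 as described above, is esterified with N-hydroxyphthalimide (N,N'-diisopropylcarbodiimide, DMAP cat.) to the ester 1,3-dioxoisoindolin-2-yl (3S,5E)-6-bromo-3-[(2-methoxypropan-2-yl)peroxy]-3,5-dimethylhex-5-enoate F12. F12 takes the place of 11 in the first stage of step 9: single-electron reduction by the photocatalyst and loss of CO2 and phthalimide anion give the same primary radical, and the sequence continues from 14 as written.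

**Further compounds**
F1 | step 9 | (4E)-5-bromo-4-methyl-2-methylidenepent-4-en-1-ol | OCC(=C)C/C(C)=C/Br
F2 | step 9 | (1E)-1-bromo-4-(bromomethyl)-2-methylpenta-1,4-diene | BrCC(=C)C/C(C)=C/Br
F3 | step 9 | (4S)-4-benzyl-3-[(2R,6E)-7-bromo-2,6-dimethyl-4-methylidenehept-6-enoyl]-1,3-oxazolidin-2-one | O=C1OC[C@H](Cc2ccccc2)N1C(=O)[C@H](C)CC(=C)C/C(C)=C/Br
F4 | step 9 | (2R,6E)-7-bromo-2,6-dimethyl-4-methylidenehept-6-en-1-ol | OC[C@H](C)CC(=C)C/C(C)=C/Br
F5 | step 9 | (2R,6E)-7-bromo-2,6-dimethyl-4-methylidenehept-6-enal | O=C[C@H](C)CC(=C)C/C(C)=C/Br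
F6 | step 9 | methyl (2E,4R,8E)-9-bromo-4,8-dimethyl-6-methylidenenona-2,8-dienoate | COC(=O)/C=C/[C@H](C)CC(=C)C/C(C)=C/Br
F7 | step 9 | methyl (2E,4R,8E)-9-bromo-4,6,8-trimethyl-6-[(triethylsilyl)peroxy]nona-2,8-dienoate (both C6 epimers) | COC(=O)/C=C/[C@H](C)CC(C)(OO[Si](CC)(CC)CC)C/C(C)=C/Br
F8 | step 5 | (R)-2-[(E)-3-bromo-2-methylprop-2-en-1-yl]-2-methyloxetane | C[C@@]1(C/C(C)=C/Br)CCO1
F9 | step 5 | (3S,5E)-6-bromo-3-hydroperoxy-3,5-dimethylhex-5-en-1-ol | OO[C@@](C)(C/C(C)=C/Br)CCO
F10 | step 5 | (3S,5E)-6-bromo-3-[(2-methoxypropan-2-yl)peroxy]-3,5-dimethylhex-5-en-1-ol | COC(C)(C)OO[C@@](C)(C/C(C)=C/Br)CCO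
F11 | step 5 | (3S,5E)-6-bromo-3-[(2-methoxypropan-2-yl)peroxy]-3,5-dimethylhex-5-enoic acid | COC(C)(C)OO[C@@](C)(C/C(C)=C/Br)CC(O)=O
F12 | step 7 | 1,3-dioxoisoindolin-2-yl (3S,5E)-6-bromo-3-[(2-methoxypropan-2-yl)peroxy]-3,5-dimethylhex-5-enoate | COC(C)(C)OO[C@@](C)(C/C(C)=C/Br)CC(=O)ON1C(=O)c2ccccc2C1=O
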